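**Retrosynthetic overview**

1. Manuifolin E (16) ⇐ removal of the 2'-O-MOM group of 15 ⇐ two-directional aromatic Claisen rearrangement of bis(prenyl ether) 14; the two O-prenyl groups protect O7 and O4' until then and end up as the C6 and C5' 1,1-dimethylallyl groups.
2. 14 ⇐ Mitsunobu closure (O1–C2) of phenol-alcohol 13 ⇐ dynamic kinetic asymmetric hydrogenation of the racemic 3-aryl-dihydrocoumarin 12, which sets C3 as R.
3. 12 ⇐ arylacetic acid 9 (ring B, C3, C2, O1) + 2-bromobenzyl bromide 4 (ring A, C4, C8a): C3–C4 by enediolate benzylation and O1–C8a by copper-catalysed arylation of the carboxylate, in one flask.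
4. Enabling feature: C3 sits between ring B (C1') and C2. With C2 at the carboxylic acid level, C3–H is benzylic and α-carbonyl and O1 is a carboxylate oxygen, so C3/O1 is a 1,3-C,O-dinucleophile matching the 1,3-dielectrophile C4 (benzylic) / C8a (ortho carbon of ring A). The same C2 carbonyl keeps C3 epimerisable for the resolution.
5. Ring order: rings A and B are bought (1, 5); ring C is closed as a lactone in step 8, reduced open in step 9 and closed again as the pyran in step 10.

Key step: step 8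

Assumption: the sense of induction of the SpiroPAP iridium catalyst on lactone 12 is not known in advance, so the ligand enantiomer written in step 9 stands for whichever enantiomer gives the 2R alcohol.

**Route**

Step 1
Reactants: 1 2-bromo-4-hydroxybenzaldehyde
Product: 2 2-bromo-4-[(3-methylbut-2-en-1-yl)oxy]benzaldehyde
Conditions: prenyl bromide, K2CO3, DMF, rt
Reagents that add atoms: prenyl bromide (1-bromo-3-methylbut-2-ene), CC(C)=CCBr
Why: Williamson ether synthesis, in which the phenoxide of 1 (acidified by the para formyl group) is alkylated at oxygen by the primary allylic bromide, the prenyl ether serving as protection of the later O7 and as the latent C6 side chain.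

Step 2
Reactants: 2 2-bromo-4-[(3-methylbut-2-en-1-yl)oxy]benzaldehyde
Product: 3 {2-bromo-4-[(3-methylbut-2-en-1-yl)oxy]phenyl}methanol
Conditions: NaBH4, MeOH, 0 °C
Reagents that add atoms: none
Why: Borohydride reduction of an aryl aldehyde is chemoselective and should leave the aryl bromide and the trisubstituted alkene untouched.

Step 3
Reactants: 3 {2-bromo-4-[(3-methylbut-2-en-1-yl)oxy]phenyl}methanol
Product: 4 2-bromo-1-(bromomethyl)-4-[(3-methylbut-2-en-1-yl)oxy]benzene
Conditions: CBr4, PPh3, CH2Cl2, 0 °C; used directly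
Reagents that add atoms: carbon tetrabromide, BrC(Br)(Br)Br
Why: Appel bromination converts the benzylic alcohol into the bromide under neutral conditions, so no HBr is present that could add to or cleave the prenyl ether.

Step 4
Reactants: 5 2,4-dihydroxybenzaldehyde
Product: 6 2-hydroxy-4-[(3-methylbut-2-en-1-yl)oxy]benzaldehyde
Conditions: prenyl bromide (1.05 equiv), K2CO3 (1.05 equiv), acetone, reflux
Reagents that add atoms: prenyl bromide (1-bromo-3-methylbut-2-ene), CC(C)=CCBr
Why: Regioselective Williamson etherification, since the 2-OH is held in a hydrogen bond to the formyl oxygen and the more acidic, unchelated 4-OH should be alkylated.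

Step 5
Reactants: 6 2-hydroxy-4-[(3-methylbut-2-en-1-yl)oxy]benzaldehyde
Product: 7 2-(methoxymethoxy)-4-[(3-methylbut-2-en-1-yl)oxy]benzaldehyde
Conditions: MOMCl, iPr2NEt, CH2Cl2, 0 → 40 °C
Reagents that add atoms: chloromethyl methyl ether (MOMCl), COCCl
Why: Acetal (MOM ether) formation on the remaining phenol gives a base- and heat-stable group that later also keeps the position between the two oxygens of ring B crowded.

Step 6
Reactants: 7 2-(methoxymethoxy)-4-[(3-methylbut-2-en-1-yl)oxy]benzaldehyde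
Product: 8 2-{2-(methoxymethoxy)-4-[(3-methylbut-2-en-1-yl)oxy]phenyl}acetonitrile
Conditions: TosMIC, KOtBu, DME, −40 °C; then MeOH, reflux
Reagents that add atoms: p-toluenesulfonylmethyl isocyanide (TosMIC), Cc1ccc(cc1)S(=O)(=O)C[N+]#[C-]
Why: van Leusen reductive cyanation homologates an aromatic aldehyde to the arylacetonitrile in one step under basic conditions that both ethers tolerate.

Step 7
Reactants: 8 2-{2-(methoxymethoxy)-4-[(3-methylbut-2-en-1-yl)oxy]phenyl}acetonitrile
Product: 9 2-{2-(methoxymethoxy)-4-[(3-methylbut-2-en-1-yl)oxy]phenyl}acetic acid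
Conditions: KOH, EtOH/H2O, reflux; then aq. KHSO4 to pH 4, 0 °C
Reagents that add atoms: potassium hydroxide, [K+].[OH-]; water, O
Why: Basic nitrile hydrolysis gives the carboxylate while the MOM and prenyl ethers, both base-stable, survive, and the cold buffered acidification should spare the MOM acetal.

Step 8
Reactants: 9 2-{2-(methoxymethoxy)-4-[(3-methylbut-2-en-1-yl)oxy]phenyl}acetic acid; 4 2-bromo-1-(bromomethyl)-4-[(3-methylbut-2-en-1-yl)oxy]benzene
Product: 12 rac-3-{2-(methoxymethoxy)-4-[(3-methylbut-2-en-1-yl)oxy]phenyl}-7-[(3-methylbut-2-en-1-yl)oxy]-3,4-dihydro-2H-chromen-2-one, via dilithium enediolate 10 (not isolated), via lithium carboxylate 11 (not isolated)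
Conditions: LiN(iPr)2 (2.1 equiv, commercial solution), THF, −78 → 0 °C; 4, −78 °C → rt; then same flask: CuI (20 mol%), 1,10-phenanthroline (40 mol%), DMF, THF distilled off, 110 °C
Reagents that add atoms: none
Why: Double deprotonation of 9 gives enediolate 10, whose carbon (C3) displaces the benzylic bromide of 4 by SN2 to form C3–C4, and the resulting carboxylate 11 is then arylated at oxygen by the ortho C–Br bond under copper catalysis (oxidative addition of the aryl bromide to the copper carboxylate, then C–O reductive elimination) to form O1–C8a. The closest known reaction types are the C-benzylation of arylacetic acid dianions and the Ullmann-type intramolecular O-arylation of carboxylates to benzo-fused lactones, run here in one flask like the known domino C-benzylation/O-arylation of 1,3-dicarbonyl compounds with 2-bromobenzyl bromides. Ring C closes as a six-membered lactone (O1, C2, C3, C4, C4a, C8a) by intramolecular C–O bond formation at the metalated C8a. The new stereocentre C3 is formed racemic on purpose, because in 12 it is α to the lactone carbonyl and benzylic to ring B, hence epimerisable, which is what step 9 needs. The step needs C- over O-alkylation and reaction of the benzylic before the aryl bromide: the dianion is carbon-nucleophilic, only the sp3 C–Br bond undergoes SN2, and the single aryl bromide ortho to the new chain leaves one site for the closure.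

Step 9
Reactants: 12 rac-3-{2-(methoxymethoxy)-4-[(3-methylbut-2-en-1-yl)oxy]phenyl}-7-[(3-methylbut-2-en-1-yl)oxy]-3,4-dihydro-2H-chromen-2-one
Product: 13 (2R)-3-{2-hydroxy-4-[(3-methylbut-2-en-1-yl)oxy]phenyl}-2-{2-(methoxymethoxy)-4-[(3-methylbut-2-en-1-yl)oxy]phenyl}propan-1-ol
Conditions: [Ir(cod)Cl]2 (0.5 mol%), (R)-SpiroPAP (1.1 mol%), KOtBu (1.1 equiv), H2 (10 atm), n-PrOH, rt; AcOH quench
Reagents that add atoms: none
Why: Dynamic kinetic resolution by asymmetric hydrogenation of a racemic α-aryl lactone, in which C3–H epimerises under KOtBu faster than reduction while the chiral iridium hydride reduces the ester carbonyl of one enantiomer preferentially, so the ligand sets C3 (R) and the carbonyl-selective catalyst should not touch the trisubstituted prenyl alkenes.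

Step 10
Reactants: 13 (2R)-3-{2-hydroxy-4-[(3-methylbut-2-en-1-yl)oxy]phenyl}-2-{2-(methoxymethoxy)-4-[(3-methylbut-2-en-1-yl)oxy]phenyl}propan-1-ol
Product: 14 (3R)-3-{2-(methoxymethoxy)-4-[(3-methylbut-2-en-1-yl)oxy]phenyl}-7-[(3-methylbut-2-en-1-yl)oxy]-3,4-dihydro-2H-chromene
Conditions: PPh3, DIAD, THF, 0 °C → rt
Reagents that add atoms: none
Why: Intramolecular Mitsunobu etherification, in which the only free phenol (O1 on C8a) displaces the activated primary hydroxyl at C2 in a 6-exo-tet closure that does not involve the C3 stereocentre.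

Step 11
Reactants: 14 (3R)-3-{2-(methoxymethoxy)-4-[(3-methylbut-2-en-1-yl)oxy]phenyl}-7-[(3-methylbut-2-en-1-yl)oxy]-3,4-dihydro-2H-chromene
Product: 15 (3R)-3-[4-hydroxy-2-(methoxymethoxy)-5-(2-methylbut-3-en-2-yl)phenyl]-6-(2-methylbut-3-en-2-yl)-3,4-dihydro-2H-chromen-7-ol
Conditions: N,N-diethylaniline, 185 °C, sealed tube, argon
Reagents that add atoms: none
Why: Two thermal aromatic Claisen rearrangements ([3,3]-sigmatropic shift, then tautomerisation) move each prenyl group from oxygen to an ortho carbon with allylic inversion to give the 1,1-dimethylallyl groups, C6 and C5' being expected over C8 and C3' because the latter lie between two oxygen substituents and would have to take a quaternary carbon between them, while the blocked para positions C4a and C1' exclude a para migration.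

Step 12
Reactants: 15 (3R)-3-[4-hydroxy-2-(methoxymethoxy)-5-(2-methylbut-3-en-2-yl)phenyl]-6-(2-methylbut-3-en-2-yl)-3,4-dihydro-2H-chromen-7-ol
Product: 16 manuifolin E, (3R)-3-[2,4-dihydroxy-5-(2-methylbut-3-en-2-yl)phenyl]-6-(2-methylbut-3-en-2-yl)-3,4-dihydro-2H-chromen-7-ol
Conditions: HCl (1.25 M in MeOH), THF, 0 °C → rt
Reagents that add atoms: none
Why: Acid-catalysed acetal exchange removes the aryl MOM ether under conditions mild enough that the monosubstituted alkenes, which would need to form secondary cations, should not be protonated.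

**Compound list**

1 | 2-bromo-4-hydroxybenzaldehyde | O=Cc1ccc(O)cc1Br | starting material
2 | 2-bromo-4-[(3-methylbut-2-en-1-yl)oxy]benzaldehyde | O=Cc1ccc(OCC=C(C)C)cc1Br | intermediate
3 | {2-bromo-4-[(3-methylbut-2-en-1-yl)oxy]phenyl}methanol | OCc1ccc(OCC=C(C)C)cc1Br | intermediate
4 | 2-bromo-1-(bromomethyl)-4-[(3-methylbut-2-en-1-yl)oxy]benzene | BrCc1ccc(OCC=C(C)C)cc1Br | intermediate
5 | 2,4-dihydroxybenzaldehyde | O=Cc1ccc(O)cc1O | starting material
6 | 2-hydroxy-4-[(3-methylbut-2-en-1-yl)oxy]benzaldehyde | O=Cc1ccc(OCC=C(C)C)cc1O | intermediate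
7 | 2-(methoxymethoxy)-4-[(3-methylbut-2-en-1-yl)oxy]benzaldehyde | COCOc1cc(OCC=C(C)C)ccc1C=O | intermediate
8 | 2-{2-(methoxymethoxy)-4-[(3-methylbut-2-en-1-yl)oxy]phenyl}acetonitrile | COCOc1cc(OCC=C(C)C)ccc1CC#N | intermediate
9 | 2-{2-(methoxymethoxy)-4-[(3-methylbut-2-en-1-yl)oxy]phenyl}acetic acid | COCOc1cc(OCC=C(C)C)ccc1CC(=O)O | intermediate
10 | dilithium enediolate of 9 | [Li+].[Li+].[O-]C([O-])=Cc1ccc(OCC=C(C)C)cc1OCOC | intermediate
11 | lithium rac-3-{2-bromo-4-[(3-methylbut-2-en-1-yl)oxy]phenyl}-2-{2-(methoxymethoxy)-4-[(3-methylbut-2-en-1-yl)oxy]phenyl}propanoate | [Li+].[O-]C(=O)C(Cc1ccc(OCC=C(C)C)cc1Br)c1ccc(OCC=C(C)C)cc1OCOC | intermediate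
12 | rac-3-{2-(methoxymethoxy)-4-[(3-methylbut-2-en-1-yl)oxy]phenyl}-7-[(3-methylbut-2-en-1-yl)oxy]-3,4-dihydro-2H-chromen-2-one | O=C1Oc2cc(OCC=C(C)C)ccc2CC1c1ccc(OCC=C(C)C)cc1OCOC | intermediate
13 | (2R)-3-{2-hydroxy-4-[(3-methylbut-2-en-1-yl)oxy]phenyl}-2-{2-(methoxymethoxy)-4-[(3-methylbut-2-en-1-yl)oxy]phenyl}propan-1-ol | OC[C@@H](c1ccc(OCC=C(C)C)cc1OCOC)Cc1ccc(OCC=C(C)C)cc1O | intermediate
14 | (3R)-3-{2-(methoxymethoxy)-4-[(3-methylbut-2-en-1-yl)oxy]phenyl}-7-[(3-methylbut-2-en-1-yl)oxy]-3,4-dihydro-2H-chromene | CC(C)=CCOc1ccc2c(c1)OC[C@@H](c1ccc(OCC=C(C)C)cc1OCOC)C2 | intermediate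
15 | (3R)-3-[4-hydroxy-2-(methoxymethoxy)-5-(2-methylbut-3-en-2-yl)phenyl]-6-(2-methylbut-3-en-2-yl)-3,4-dihydro-2H-chromen-7-ol | C=CC(C)(C)c1cc2c(cc1O)OC[C@@H](c1cc(C(C)(C)C=C)c(O)cc1OCOC)C2 | intermediate
16 | manuifolin E | C=CC(C)(C)c1cc2c(cc1O)OC[C@@H](c1cc(C(C)(C)C=C)c(O)cc1O)C2 | target

**Step count**

Total: 12 steps. Longest linear sequence: 9 steps (5 → 16, steps 4 to 12).

**Three steps most likely to fail**

Step 8. The copper-mediated C–O closure at the electron-rich, ortho-substituted aryl bromide may be slow, so that protodebromination or decarboxylation competes at 110 °C. The fallback sets out from 6 and 9 and makes ring C differently, the ring oxygen then coming from the phenol of 6. Carbodiimide coupling (EDC·HCl, DMAP, CH2Cl2) should give the aryl ester 2-formyl-5-[(3-methylbut-2-en-1-yl)oxy]phenyl 2-{2-(methoxymethoxy)-4-[(3-methylbut-2-en-1-yl)oxy]phenyl}acetate F1. Added DBU (catalytic) should then effect intramolecular Knoevenagel condensation to the 3-arylcoumarin 3-{2-(methoxymethoxy)-4-[(3-methylbut-2-en-1-yl)oxy]phenyl}-7-[(3-methylbut-2-en-1-yl)oxy]-2H-chromen-2-one F2. Conjugate reduction of F2 with LiBH(s-Bu)3 (THF, −78 °C, NH4Cl quench) comes back to the route at 12.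

Step 9. Enantioselectivity may erode if alkoxide opening of the aryl lactone or slow epimerisation at C3 takes the reduction out of the dynamic regime. The fallback sets out from 9 and 4 and uses auxiliary control (Evans alkylation) instead of catalytic resolution. EDC·HCl/DMAP coupling of 9 with (R)-4-benzyl-1,3-oxazolidin-2-one gives the imide (4R)-4-benzyl-3-(2-{2-(methoxymethoxy)-4-[(3-methylbut-2-en-1-yl)oxy]phenyl}acetyl)-1,3-oxazolidin-2-one F3. NaN(SiMe3)2 (THF, −78 °C) and then 4 give the alkylated imide (4R)-4-benzyl-3-[(2R)-3-{2-bromo-4-[(3-methylbut-2-en-1-yl)oxy]phenyl}-2-{2-(methoxymethoxy)-4-[(3-methylbut-2-en-1-yl)oxy]phenyl}propanoyl]-1,3-oxazolidin-2-one F4, the benzyl group of the auxiliary shielding one face of the chelated Z-enolate. LiBH4 (THF, MeOH, 0 °C) releases the bromo alcohol (2R)-3-{2-bromo-4-[(3-methylbut-2-en-1-yl)oxy]phenyl}-2-{2-(methoxymethoxy)-4-[(3-methylbut-2-en-1-yl)oxy]phenyl}propan-1-ol F5 and the auxiliary. Intramolecular palladium-catalysed aryl etherification (Pd(OAc)2, 2-(di-tert-butylphosphino)-1,1'-binaphthyl, Cs2CO3, toluene, 70 °C) closes ring C and comes back at 14.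

Step 11. Migration may go in part to the positions between the oxygens (C8, C3'), and the new ortho-allyl phenols may cyclise thermally onto their alkenes. The fallback sets out from 14 and installs the side chains by cross-coupling.
- Palladium-catalysed removal of both prenyl ethers (Pd(PPh3)4, morpholine, THF, 60 °C) gives the diphenol (3R)-3-[4-hydroxy-2-(methoxymethoxy)phenyl]-3,4-dihydro-2H-chromen-7-ol F6.
- NBS (2 equiv, MeCN, −20 °C) should brominate ortho to each free hydroxyl and para to the ring or MOM ether oxygen, giving (3R)-6-bromo-3-[5-bromo-4-hydroxy-2-(methoxymethoxy)phenyl]-3,4-dihydro-2H-chromen-7-ol F7.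
- MOMCl/iPr2NEt gives (3R)-6-bromo-3-[5-bromo-2,4-bis(methoxymethoxy)phenyl]-7-(methoxymethoxy)-3,4-dihydro-2H-chromene F8.
- Twofold γ-selective Suzuki–Miyaura coupling with prenylboronic acid pinacol ester (Pd(OAc)2, bulky di-tert-butyl biaryl phosphine, K3PO4, THF/H2O, 40 °C) gives (3R)-3-[2,4-bis(methoxymethoxy)-5-(2-methylbut-3-en-2-yl)phenyl]-7-(methoxymethoxy)-6-(2-methylbut-3-en-2-yl)-3,4-dihydro-2H-chromene F9.
- The conditions of step 12 then remove the three MOM groups and come back at 16.

**Further compounds**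

F1 | step 8 | 2-formyl-5-[(3-methylbut-2-en-1-yl)oxy]phenyl 2-{2-(methoxymethoxy)-4-[(3-methylbut-2-en-1-yl)oxy]phenyl}acetate | O=Cc1ccc(OCC=C(C)C)cc1OC(=O)Cc1ccc(OCC=C(C)C)cc1OCOC
F2 | step 8 | 3-{2-(methoxymethoxy)-4-[(3-methylbut-2-en-1-yl)oxy]phenyl}-7-[(3-methylbut-2-en-1-yl)oxy]-2H-chromen-2-one | O=C1Oc2cc(OCC=C(C)C)ccc2C=C1c1ccc(OCC=C(C)C)cc1OCOC
F3 | step 9 | (4R)-4-benzyl-3-(2-{2-(methoxymethoxy)-4-[(3-methylbut-2-en-1-yl)oxy]phenyl}acetyl)-1,3-oxazolidin-2-one | O=C(Cc1ccc(OCC=C(C)C)cc1OCOC)N1C(=O)OC[C@H]1Cc1ccccc1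
F4 | step 9 | (4R)-4-benzyl-3-[(2R)-3-{2-bromo-4-[(3-methylbut-2-en-1-yl)oxy]phenyl}-2-{2-(methoxymethoxy)-4-[(3-methylbut-2-en-1-yl)oxy]phenyl}propanoyl]-1,3-oxazolidin-2-one | O=C([C@H](Cc1ccc(OCC=C(C)C)cc1Br)c1ccc(OCC=C(C)C)cc1OCOC)N1C(=O)OC[C@H]1Cc1ccccc1
F5 | step 9 | (2R)-3-{2-bromo-4-[(3-methylbut-2-en-1-yl)oxy]phenyl}-2-{2-(methoxymethoxy)-4-[(3-methylbut-2-en-1-yl)oxy]phenyl}propan-1-ol | OC[C@@H](c1ccc(OCC=C(C)C)cc1OCOC)Cc1ccc(OCC=C(C)C)cc1Br
F6 | step 11 | (3R)-3-[4-hydroxy-2-(methoxymethoxy)phenyl]-3,4-dihydro-2H-chromen-7-ol | Oc1ccc2c(c1)OC[C@@H](c1ccc(O)cc1OCOC)C2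
F7 | step 11 | (3R)-6-bromo-3-[5-bromo-4-hydroxy-2-(methoxymethoxy)phenyl]-3,4-dihydro-2H-chromen-7-ol | Brc1cc2c(cc1O)OC[C@@H](c1cc(Br)c(O)cc1OCOC)C2
F8 | step 11 | (3R)-6-bromo-3-[5-bromo-2,4-bis(methoxymethoxy)phenyl]-7-(methoxymethoxy)-3,4-dihydro-2H-chromene | Brc1cc2c(cc1OCOC)OC[C@@H](c1cc(Br)c(OCOC)cc1OCOC)C2
F9 | step 11 | (3R)-3-[2,4-bis(methoxymethoxy)-5-(2-methylbut-3-en-2-yl)phenyl]-7-(methoxymethoxy)-6-(2-methylbut-3-en-2-yl)-3,4-dihydro-2H-chromene | C=CC(C)(C)c1cc2c(cc1OCOC)OC[C@@H](c1cc(C(C)(C)C=C)c(OCOC)cc1OCOC)C2
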